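**Retrosynthetic overview**
- The para-hydroxyl is taken off first: hydroquinone ⇐ p-benzoquinone ⇐ 2-alkyl-6-methylphenol (Teuber oxidative dearomatization, then dithionite), so no oxygen protecting group is needed anywhere.
- C8'–C9' (allyl–vinyl) bond: Stille coupling of an aryl-C10 allylic bromide with an (S,E)-γ-hydroxy vinylstannane.
- Aryl–C1' bond (key step): dearomative ortho-C-allylation of sodium o-cresolate, through a cyclohexa-2,4-dienone, with unprotected ω-hydroxygeranyl chloride (from geranyl chloride by SeO2 oxidation).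
- Carbinol stereocentre: Sharpless epoxidation of geraniol, epoxy chloride to tertiary propargylic alcohol, then syn-hydrostannation to fix the 9E alkene.
- Rings: none is built; the benzene ring of o-cresol is bought intact, loses its aromaticity twice (dienone, then quinone) and regains it each time.

Assumption: the SMILES is read as the (11S)-carbinol with 2E,6E,9E alkenes; "single enantiomer" means the enantiomeric purity the Sharpless epoxidation delivers (about 91–95% ee).

**Step 1**
Reactants: 1 geraniol
Product: 2 [(2S,3S)-3-methyl-3-(4-methylpent-3-en-1-yl)oxiran-2-yl]methanol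
Conditions: Ti(OiPr)4 (5 mol %), L-(+)-diethyl tartrate (7 mol %), t-BuOOH, 4 Å MS, CH2Cl2, −20 °C
Reagents that add atoms: tert-butyl hydroperoxide CC(C)(C)OO
Why: Katsuki–Sharpless asymmetric epoxidation, in which the L-(+)-tartrate titanium catalyst epoxidizes only the allylic-alcohol alkene and gives the (2S,3S) epoxide, so that C3 (the later C11 carbinol carbon) is set as S.

**Step 2**
Reactants: 2 [(2S,3S)-3-methyl-3-(4-methylpent-3-en-1-yl)oxiran-2-yl]methanol
Product: 3 (2S,3R)-3-(chloromethyl)-2-methyl-2-(4-methylpent-3-en-1-yl)oxirane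
Conditions: PPh3, CCl4, NaHCO3, reflux
Reagents that add atoms: carbon tetrachloride ClC(Cl)(Cl)Cl
Why: Appel chlorination replaces the primary hydroxyl by SN2 under buffered, non-acidic conditions that leave the trisubstituted epoxide and both stereocentres untouched (the descriptor at the CH carbon changes only because the priorities change).

**Step 3**
Reactants: 3 (2S,3R)-3-(chloromethyl)-2-methyl-2-(4-methylpent-3-en-1-yl)oxirane
Product: 5 (3S)-3,7-dimethyloct-6-en-1-yn-3-ol, via lithium chloroalkenyl alkoxide 4 (not isolated)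
Conditions: LiN(iPr)2 (3.5 equiv), THF, −35 → 0 °C; aq NH4Cl
Reagents that add atoms: none
Why: Yadav–Takano alkynol synthesis, in which deprotonation of CH2Cl opens the epoxide by β-elimination at the C2–O bond and a second dehydrochlorination gives the alkyne; the C3–O bond is never broken, so the S carbinol is retained.

**Step 4**
Reactants: 5 (3S)-3,7-dimethyloct-6-en-1-yn-3-ol
Product: 6 (1E,3S)-3,7-dimethyl-1-(tributylstannyl)octa-1,6-dien-3-ol
Conditions: Bu3SnH, PdCl2(PPh3)2 (2 mol %), THF, 0 → 25 °C
Reagents that add atoms: tributyltin hydride CCCC[SnH](CCCC)CCCC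
Why: palladium-catalysed syn-hydrostannation puts tin on the terminal carbon, away from the bulky tertiary carbinol, and so fixes the E alkene; it is a pure addition that leaves the carbinol centre and the trisubstituted alkene alone.

**Step 5**
Reactants: 7 geranyl chloride
Product: 8 (2E,6E)-8-chloro-2,6-dimethylocta-2,6-dien-1-ol
Conditions: SeO2 (10 mol %), salicylic acid (10 mol %), t-BuOOH (3 equiv), CH2Cl2, 0 → 25 °C
Reagents that add atoms: tert-butyl hydroperoxide CC(C)(C)OO (terminal oxidant), selenium dioxide O=[Se]=O (oxygen carrier)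
Why: Sharpless–Umbreit allylic oxidation (ene reaction, then [2,3]-sigmatropic shift) hydroxylates the (E)-methyl group of the electron-rich terminal alkene, while the 2,3-alkene is deactivated by the allylic chloride, which survives these neutral, non-nucleophilic conditions.

**Step 6**
Reactants: 8 (2E,6E)-8-chloro-2,6-dimethylocta-2,6-dien-1-ol, 9 o-cresol (2-methylphenol)
Product: 12 2-[(2E,6E)-8-hydroxy-3,7-dimethylocta-2,6-dien-1-yl]-6-methylphenol, via sodium 2-methylphenolate 10 (not isolated), via 6-alkyl-2-methylcyclohexa-2,4-dienone 11 (not isolated)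
Conditions: NaH, toluene, 0 → 25 °C (3 equiv each of 9 and NaH); then 8, 25–45 °C; aq NH4Cl
Reagents that add atoms: none
Why: Claisen-type C-alkylation of an ambident phenolate, in which the tight sodium ion pair in a non-polar medium shields oxygen and delivers the allylic chloride by SN2 to the one free ortho carbon, so the ring loses its aromaticity as dienone 11 and regains it by tautomerization; the E alkenes are not touched, the transient C6 centre disappears, and the phenolate is too weak a base to deprotonate the primary alcohol of 8.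

**Step 7**
Reactants: 12 2-[(2E,6E)-8-hydroxy-3,7-dimethylocta-2,6-dien-1-yl]-6-methylphenol
Product: 13 2-[(2E,6E)-8-bromo-3,7-dimethylocta-2,6-dien-1-yl]-6-methylphenol
Conditions: CBr4, PPh3, CH2Cl2, −20 → 0 °C; used at once
Reagents that add atoms: carbon tetrabromide BrC(Br)(Br)Br
Why: Appel bromination converts only the primary allylic alcohol by SN2 under neutral conditions; the phenol is not brominated, and without base it does not alkylate itself or close to a chroman.

**Step 8**
Reactants: 13 2-[(2E,6E)-8-bromo-3,7-dimethylocta-2,6-dien-1-yl]-6-methylphenol, 6 (1E,3S)-3,7-dimethyl-1-(tributylstannyl)octa-1,6-dien-3-ol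
Product: 14 2-[(2E,6E,9E,11S)-11-hydroxy-3,7,11,15-tetramethylhexadeca-2,6,9,14-tetraen-1-yl]-6-methylphenol
Conditions: Pd2(dba)3 (2.5 mol %), AsPh3 (10 mol %), THF, 25–45 °C, Ar
Reagents that add atoms: none
Why: Stille allyl–vinyl coupling, in which the allylic bromide adds oxidatively to zerovalent palladium and the vinyl group is transferred with retention to the less hindered CH2 terminus, giving the skipped 6E,9E diene; the conditions are neutral, so the free phenol and the tertiary allylic alcohol survive and the S centre is not touched.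

**Step 9**
Reactants: 14 2-[(2E,6E,9E,11S)-11-hydroxy-3,7,11,15-tetramethylhexadeca-2,6,9,14-tetraen-1-yl]-6-methylphenol
Product: 16 2-[(2E,6E,9E,11S)-11-hydroxy-3,7,11,15-tetramethylhexadeca-2,6,9,14-tetraen-1-yl]-6-methylbenzene-1,4-diol (the target), via quinone 15 (not isolated)
Conditions: (KSO3)2NO (2.5 equiv), KH2PO4, acetone/H2O, 20 °C; then Na2S2O4, H2O/Et2O, Ar
Reagents that add atoms: potassium nitrosodisulfonate (KSO3)2NO [K+].[K+].[O]N(S(=O)(=O)[O-])S(=O)(=O)[O-]
Why: Teuber oxidation, in which two equivalents of the nitroxyl radical turn the 2,6-dialkylphenol with a free para position into the p-benzoquinone (the second dearomatization), a reaction that is selective for the phenol over alkenes and the tertiary alcohol at pH 6; dithionite then reduces the quinone to the hydroquinone in the same flask, and no stereocentre is involved.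

**Compound list**
1 | geraniol, (2E)-3,7-dimethylocta-2,6-dien-1-ol | CC(C)=CCC/C(C)=C/CO | starting material
2 | [(2S,3S)-3-methyl-3-(4-methylpent-3-en-1-yl)oxiran-2-yl]methanol | CC(C)=CCC[C@]1(C)O[C@H]1CO | intermediate
3 | (2S,3R)-3-(chloromethyl)-2-methyl-2-(4-methylpent-3-en-1-yl)oxirane | CC(C)=CCC[C@]1(C)O[C@H]1CCl | intermediate
4 | lithium (3S)-1-chloro-3,7-dimethylocta-1,6-dien-3-olate (E/Z mixture at C1=C2, not isolated) | CC(C)=CCC[C@](C)([O-])C=CCl.[Li+] | intermediate
5 | (3S)-3,7-dimethyloct-6-en-1-yn-3-ol, (S)-dehydrolinalool | CC(C)=CCC[C@](C)(O)C#C | intermediate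
6 | (1E,3S)-3,7-dimethyl-1-(tributylstannyl)octa-1,6-dien-3-ol | CC(C)=CCC[C@](C)(O)/C=C/[Sn](CCCC)(CCCC)CCCC | intermediate
7 | geranyl chloride, (2E)-1-chloro-3,7-dimethylocta-2,6-diene | CC(C)=CCC/C(C)=C/CCl | starting material
8 | (2E,6E)-8-chloro-2,6-dimethylocta-2,6-dien-1-ol | OC/C(C)=C/CC/C(C)=C/CCl | intermediate
9 | o-cresol, 2-methylphenol | Cc1ccccc1O | starting material
10 | sodium 2-methylphenolate (not isolated) | Cc1ccccc1[O-].[Na+] | intermediate
11 | 6-[(2E,6E)-8-hydroxy-3,7-dimethylocta-2,6-dien-1-yl]-2-methylcyclohexa-2,4-dien-1-one (racemic at C6, not isolated) | CC1=CC=CC(C/C=C(\C)CC/C=C(\C)CO)C1=O | intermediate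
12 | 2-[(2E,6E)-8-hydroxy-3,7-dimethylocta-2,6-dien-1-yl]-6-methylphenol | Cc1cccc(C/C=C(\C)CC/C=C(\C)CO)c1O | intermediate
13 | 2-[(2E,6E)-8-bromo-3,7-dimethylocta-2,6-dien-1-yl]-6-methylphenol | Cc1cccc(C/C=C(\C)CC/C=C(\C)CBr)c1O | intermediate
14 | 2-[(2E,6E,9E,11S)-11-hydroxy-3,7,11,15-tetramethylhexadeca-2,6,9,14-tetraen-1-yl]-6-methylphenol | CC(C)=CCC[C@](C)(O)/C=C/C/C(C)=C/CC/C(C)=C/Cc1cccc(C)c1O | intermediate
15 | 2-[(2E,6E,9E,11S)-11-hydroxy-3,7,11,15-tetramethylhexadeca-2,6,9,14-tetraen-1-yl]-6-methylcyclohexa-2,5-diene-1,4-dione (not isolated) | CC(C)=CCC[C@](C)(O)/C=C/C/C(C)=C/CC/C(C)=C/CC1=CC(=O)C=C(C)C1=O | intermediate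
16 | 2-[(2E,6E,9E,11S)-11-hydroxy-3,7,11,15-tetramethylhexadeca-2,6,9,14-tetraen-1-yl]-6-methylbenzene-1,4-diol | CC(C)=CCC[C@](C)(O)/C=C/C/C(C)=C/CC/C(C)=C/Cc1cc(O)cc(C)c1O | target

**Step count**
Total: 9 steps. Longest linear sequence: 6 steps (1, 2, 3, 4, 8, 9 from geraniol); the arene branch (5, 6, 7, 8, 9 from geranyl chloride) is 5 steps.

**Steps most likely to fail, with fallbacks**

Step 5 is the least precedented: SeO2 oxidation next to an allylic chloride may over-oxidize to the enal or lose chloride. The fallback moves the allylic oxidation behind the arene attachment, so that no allylic halide is present. It sets out from o-cresol 9, whose sodium salt 10 is C-allylated as in step 6 (NaH, toluene) with commercial geranyl bromide F1 to give 2-geranyl-6-methylphenol F2. Ac2O/pyridine gives the aryl acetate F3. SeO2 (10 mol %)/t-BuOOH then hydroxylates the terminal (E)-methyl group to give the hydroxy acetate F4. K2CO3/MeOH removes the acetate, and the route is rejoined at 12.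

Step 6, the key step, depends on the ambident phenolate reacting at the ortho carbon rather than at oxygen or the para carbon. The fallback fixes the position with a halogen instead of the ion pair. It sets out from 8. Commercial 2-bromo-6-methylphenol F5 is treated with n-BuLi (2.1 equiv, THF, −78 → 0 °C; O–H deprotonation and Br/Li exchange) to give the O,C-dilithio species F6. Separately, 8 is deprotonated with n-BuLi (1.0 equiv, −78 °C) to its lithium alkoxide F7, which is added together with CuBr·SMe2 (10 mol %). SN2 coupling at the allylic chloride and aqueous NH4Cl work-up give 12, where the route is rejoined.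

Step 9 exposes a skipped diene with a doubly allylic CH2, a tertiary allylic alcohol and a very lipophilic substrate to a radical oxidant in a partly aqueous medium, and the product is air-sensitive. The fallback does the oxidative dearomatization on the simple alcohol before those groups exist. It sets out from 12, which (KSO3)2NO/KH2PO4 oxidizes to the quinone alcohol F8. Because PPh3 adds to quinones, the bromide F9 is made without phosphine (MsCl, 2,4,6-collidine, then LiBr, THF, 0 °C). Stille coupling of F9 with stannane 6 under the conditions of step 8 gives quinone 15, where the route is rejoined; only the Na2S2O4 reduction to 16 remains.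

**Further compounds**
F1 | step 5 | geranyl bromide, (2E)-1-bromo-3,7-dimethylocta-2,6-diene (commercial) | CC(C)=CCC/C(C)=C/CBr
F2 | step 5 | 2-[(2E)-3,7-dimethylocta-2,6-dien-1-yl]-6-methylphenol | Cc1cccc(C/C=C(\C)CCC=C(C)C)c1O
F3 | step 5 | 2-[(2E)-3,7-dimethylocta-2,6-dien-1-yl]-6-methylphenyl acetate | CC(=O)Oc1c(C)cccc1C/C=C(\C)CCC=C(C)C
F4 | step 5 | 2-[(2E,6E)-8-hydroxy-3,7-dimethylocta-2,6-dien-1-yl]-6-methylphenyl acetate | CC(=O)Oc1c(C)cccc1C/C=C(\C)CC/C=C(\C)CO
F5 | step 6 | 2-bromo-6-methylphenol (commercial) | Cc1cccc(Br)c1O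
F6 | step 6 | lithium 2-lithio-6-methylphenolate | [Li]c1cccc(C)c1O[Li]
F7 | step 6 | lithium (2E,6E)-8-chloro-2,6-dimethylocta-2,6-dien-1-olate | [Li+].[O-]C/C(C)=C/CC/C(C)=C/CCl
F8 | step 9 | 2-[(2E,6E)-8-hydroxy-3,7-dimethylocta-2,6-dien-1-yl]-6-methylcyclohexa-2,5-diene-1,4-dione | CC1=CC(=O)C=C(C/C=C(\C)CC/C=C(\C)CO)C1=O
F9 | step 9 | 2-[(2E,6E)-8-bromo-3,7-dimethylocta-2,6-dien-1-yl]-6-methylcyclohexa-2,5-diene-1,4-dione | CC1=CC(=O)C=C(C/C=C(\C)CC/C=C(\C)CBr)C1=O
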